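## Analysis of the target

Locants follow the germacrane skeleton: ring carbons C1–C10, C14 the methyl on C10, C15 the methyl on C4, C11–C13 the branch on C7, C2′ the carbinol carbon of the side-chain acid.

Target 46 is a cyclodecane (C1–C10) in which one oxygen links C1 and C4, giving a tetrahydrofuran whose C1 is a hemiketal. A γ-ylidenebutenolide is fused at C6–C7: lactone oxygen on C6, carbonyl C12, C7=C11 and the 5E enol double bond C5=C6. C11 carries CH2OAc (C13) and O8 carries an (R)-3-chloro-2-hydroxy-2-methylpropanoyl group. There are five stereocentres (1S, 4R, 8S, 10R, 2′R), but C1 is not independent: a one-atom bridge across the ten-membered ring can only join cis positions of the tetrahydrofuran, so C1 follows C4. C4 and C8 are 1,5-related across C6 and cannot easily control each other, and C10 is α to the latent C1 ketone and therefore epimerisable in the open hydroxy-ketone form. The sensitive groups are the hemiketal, the enol lactone (an acyl donor within a dienolide), the primary allylic acetate, the chlorohydrin ester (closes to an epoxide with base) and the C8 ester, whose hydrogen is γ to the lactone carbonyl. The difficulties are the ten-membered ring, the annulation of the butenolide on the correct side of C6, and the late differentiation of O8 and O13. The strategy rests on the segment C4–C5–C6–C7–C8: tertiary oxygen at C4, ketone level at C6, secondary oxygen at C8, with C5 and C7 methylene-derived. This is the pattern left by a C6 acyl dianion equivalent that has opened two epoxides.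

## Retrosynthetic reasoning

**C8 ester and hemiketal.** The chlorohydrin and the free hemiketal are the most base- and nucleophile-sensitive parts, so they are unveiled last. Target 46 is taken back to epoxy ester 44 through 45: chloride opens the glycidate at its CH2, and the methyl ketal at C1 is hydrolysed. Cutting the O8–acyl bond of 44 gives alcohol 41 and epoxy acid 43, which comes from bromohydrin acid 42. The epoxide stands in for both the tertiary hydroxyl and the chloride, so no protecting group is needed on a hindered tertiary alcohol.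

**O13/O8 differentiation.** Acetate 41 comes from diol 40 by acylation of the primary hydroxyl, and 40 from bis-silyl ether 39. Both silyl ethers fall together, and steric difference then separates O13 from O8.

**Butenolide.** Dienolide 39 is cut at O6–C12 and C7–C11. Backwards this passes hydroxybutenolide 38, keto ester 37 and aldol adduct 36 to ketone 30 and α-keto ester 33 (from 31 through 32). Ester 33 brings C11, C12 and C13 at the final oxidation level. The C6 ketone provides the nucleophilic C7 and later the enol oxygen. The forward sequence has to engage C7 and not C5, and has to place C12 cis to C6.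

**Oxygen bridge and C6 carbonyl.** Ketone 30 comes from thioketal 29, and 29 from silyl ether ketone 27 by transannular ketalisation through 28. The bridged methyl ketal masks the C1 ketone and O4 at once, so C6 is the only enolisable carbonyl in 30.

**C10 and the ring.** Ketone 27 comes from enone 26 by conjugate reduction, 26 from allylic alcohol 25, and 25 from iodo aldehyde 24 by cutting C1–C10. This is the one ring bond between a carbonyl-derived carbon and the branch-bearing C10. It lies away from C4 and C8, and it lets a terminal alkyne supply both C10 and C14.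

**Functional-group adjustment.** Aldehyde 24 comes from alcohol 23, 23 from iodoalkene 21, 21 from alkyne 19, and 19 from 18 and 17. These steps silylate O4, free and hydroiodinate the alkyne, and oxidise C1.

**Linchpin coupling.** Chain 17 is cut at C6–C7 and C5–C6 into silyl dithiane 3 and epoxides 8 and 13. Both bonds are made at unsubstituted epoxide carbons, so C8 and C4 come in with the epoxides, and all ten ring carbons are assembled in one flask.

**Components.** Dithiane 3 comes from 1. Epoxide 8 comes from 4 and 5 through chlorohydrin 7. Epoxide 13 comes from 9 and 10 through diol 11. For 13, opening of the glycidol epoxide followed by reclosure on the other side is preferred over displacement at a glycidol sulfonate: direct displacement and opening–reclosure give opposite enantiomers, so any leakage between the two paths would erode enantiopurity. The opening–reclosure path requires the (S)-glycidol 9.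

## Alternatives that were turned down

**Alternative 1:** The ring is cut at C8–C9 and the butenolide is carried as a 2-silylfuran. In the forward step CrCl2 converts the allylic bromide of furan aldehyde A1 into an allylchromium species that adds to the C8 formyl group. This gives carbinol A2, closes the ten-membered ring and creates C8.
- For: the furan holds C11–C13 and the lactone oxygen in place from the start, so the question of which side of C6 is annulated never arises. On this point it is stronger than the chosen route, which must distinguish C7 from C5 in step 19. Allylchromium additions are also mild and aldehyde-selective.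
- Against: C8 is created in the ring-closing event, controlled only by the conformation of a forming medium ring. The bridged ketal next to an exo-methylene must be built before cyclisation. C10 still has to be reduced afterwards, and the furan must be oxidised to the ylidenebutenolide late, beside an allylic alcohol and a 1,1-disubstituted alkene.
- Comparison: the chosen strategy takes C4 and C8 from enantiopure epoxides, where the configuration is certain, and pays for it with a longer butenolide annulation.

**Alternative 2:** The ring is cut at C2–C3. Pd(PPh3)4 ionises allylic carbonate A3 to a π-allyl complex over C3–C5, and the β-keto sulfone carbanion at C2 attacks C3 to give macrocycle A4 with an E C4=C5 alkene.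
- For: allylic alkylation by zerovalent palladium with a stabilised carbanion is among the most dependable medium-ring closures, attack at the less hindered terminus is expected, and the butenolide is already present. For ring closure it is at least as strong as the chromium-mediated closure used here.
- Against: after cyclisation the oxidation pattern is far from the target. The sulfone must be removed, C4=C5 epoxidised with face selectivity left to the macrocycle, the epoxide opened from O1, and C5=C6 then introduced by a separate dehydrogenation. C4 is thus set late under substrate control, and the C6 stereocentre is made only to be destroyed.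
- Comparison: the chosen strategy delivers C4 as a tertiary ether of fixed configuration and C6 already at the ketone level.

**Alternative 3:** The lactone is cut at C11–C12 and C12–O. PdCl2(PPh3)2, CO and Et3N convert Z-β-iodoenone A5 into butenolide A6 by oxidative addition, CO insertion and capture of the acylpalladium by the enol oxygen of the C6 ketone, which also creates C5=C6.
- For: one step delivers the whole ylidenebutenolide, the iodide fixes the regiochemistry, and enolisation can only go toward C5. In step economy it is clearly stronger than steps 19–22 of the chosen route.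
- Against: it is an endgame only. It presupposes the ten-membered hemiketal and a tetrasubstituted β-iodoenone of defined geometry at C7=C11, whose stereoselective preparation inside the macrocycle beside the C8 stereocentre is unsolved. Oxidative addition at so hindered a vinyl iodide is slow, and the free hemiketal hydroxyl can compete for the acylpalladium.
- Comparison: the chosen strategy answers how the C1–C10 chain with C4 and C8 is assembled, and accepts four steps for the lactone.

Key step: step 6

Assumptions:
- Compounds 1, 4, 5, 9, 10, 31 and 42 are taken as commercial.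
- The 10R epimer of ketone 27 is assumed to be the thermodynamically preferred one, so that base equilibration can correct the protonation in step 14.

## Route

Step 1
Reactants: 1 1,3-dithiane
Product: 3 2-(tert-butyldimethylsilyl)-1,3-dithiane, via 2-lithio-1,3-dithiane 2 (not isolated)
Conditions: n-BuLi, THF, −30 °C; TBSCl, −78 °C → rt
Reagents that add atoms: tert-butyldimethylsilyl chloride, CC(C)(C)[Si](C)(C)Cl
Why: Corey–Seebach metalation of the C2–H flanked by two sulfur atoms, followed by C-silylation; the silyl group is the migrating group of the key step.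

Step 2
Reactants: 4 trimethylsilylacetylene; 5 (S)-epichlorohydrin
Product: 7 (S)-1-chloro-5-(trimethylsilyl)pent-4-yn-2-ol, via lithium (trimethylsilyl)acetylide 6 (not isolated)
Conditions: n-BuLi, THF, −78 °C; BF3·OEt2; then 5, −78 °C; H2O work-up
Reagents that add atoms: none
Why: BF3-promoted alkynylation of an epoxide; the acetylide attacks the unsubstituted epoxide carbon faster than it displaces chloride, and the carbinol carbon is not a reaction centre, so 7 keeps the configuration of 5.

Step 3
Reactants: 7 (S)-1-chloro-5-(trimethylsilyl)pent-4-yn-2-ol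
Product: 8 (S)-trimethyl[3-(oxiran-2-yl)prop-1-yn-1-yl]silane
Conditions: NaH, THF, 0 °C → rt
Reagents that add atoms: none
Why: Intramolecular Williamson ether synthesis (3-exo-tet) at the primary chloride; the stereocentre is untouched, and the aprotic base avoids loss of the alkynyl silyl group.

Step 4
Reactants: 9 (S)-2-methylglycidol; 10 vinylmagnesium bromide
Product: 11 (R)-2-methylpent-4-ene-1,2-diol
Conditions: 10 (2.5 equiv), CuI (0.1 equiv), THF, −30 → 0 °C; 1 M HCl work-up
Reagents that add atoms: none
Why: Copper-catalysed Grignard opening of the epoxide at its unsubstituted carbon (SN2) after deprotonation of the hydroxyl by the first equivalent; the quaternary carbon is not attacked, and the former epoxide CH2 becomes the allylic CH2 of 11.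

Step 5
Reactants: 11 (R)-2-methylpent-4-ene-1,2-diol
Product: 13 (R)-2-allyl-2-methyloxirane, via primary tosylate 12 (not isolated)
Conditions: NaH (2.2 equiv), THF, 0 °C; N-tosylimidazole (1.05 equiv), 0 °C → rt
Reagents that add atoms: none
Why: Selective sulfonylation of the primary alkoxide followed by Williamson closure by the tertiary alkoxide; the quaternary stereocentre is not a reaction centre, so the former CH2OH becomes the epoxide CH2 and the descriptor stays R.

Step 6
Reactants: 3 2-(tert-butyldimethylsilyl)-1,3-dithiane; 8 (S)-trimethyl[3-(oxiran-2-yl)prop-1-yn-1-yl]silane; 13 (R)-2-allyl-2-methyloxirane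
Product: 17 (R)-1-{2-[(S)-2-(tert-butyldimethylsilyloxy)-5-(trimethylsilyl)pent-4-yn-1-yl]-1,3-dithian-2-yl}-2-methylpent-4-en-2-ol, via lithiated silyl dithiane 14 (not isolated), via first-epoxide alkoxide 15 (not isolated), via silyl-migrated dithiane anion 16 (not isolated)
Conditions: 3, t-BuLi, Et2O, −78 → −45 °C; 8, Et2O, −78 → −25 °C; then 13, HMPA, Et2O, −78 → 0 °C; H2O work-up
Reagents that add atoms: none
Why: Lithiated 14 opens the monosubstituted epoxide 8 at its CH2 terminus (SN2), forming C6–C7 and the C8 lithium alkoxide 15, which in ether keeps silicon on carbon. Addition of HMPA solvates lithium and triggers a 1,4-shift of silicon from C6 to O8 (Brook rearrangement), which protects O8 and regenerates a dithiane carbanion 16 at C6. This anion opens the 2,2-disubstituted epoxide 13 at its CH2 terminus, forming C5–C6 and the C4 tertiary alkoxide. The closest known reaction type is the solvent-gated multicomponent coupling of a 2-silyl-1,3-dithiane with two different epoxides. No ring is closed and no stereocentre is created: both openings occur at unsubstituted carbons, so C8 and C4 keep the configurations of 8 and 13. The selectivity needed is one epoxide per alkylation in a fixed order; it is secured by the order of addition and by withholding HMPA until 8 is consumed, because without silyl migration there is no second carbanion. Regioselectivity follows from the steric preference for the unsubstituted epoxide carbon, and the C-silylated alkyne is inert to the carbanion.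

Step 7
Reactants: 17 (R)-1-{2-[(S)-2-(tert-butyldimethylsilyloxy)-5-(trimethylsilyl)pent-4-yn-1-yl]-1,3-dithian-2-yl}-2-methylpent-4-en-2-ol
Product: 18 2-[(R)-2-methyl-2-(triethylsilyloxy)pent-4-en-1-yl]-2-[(S)-2-(tert-butyldimethylsilyloxy)-5-(trimethylsilyl)pent-4-yn-1-yl]-1,3-dithiane
Conditions: TESOTf, 2,6-lutidine, CH2Cl2, −78 → 0 °C
Reagents that add atoms: triethylsilyl trifluoromethanesulfonate, CC[Si](CC)(CC)OS(=O)(=O)C(F)(F)F
Why: Silyl triflate with a hindered pyridine base silylates tertiary alcohols; O4 must be masked so that the C1 aldehyde made later does not close to a lactol that would resist ring closure.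

Step 8
Reactants: 18 2-[(R)-2-methyl-2-(triethylsilyloxy)pent-4-en-1-yl]-2-[(S)-2-(tert-butyldimethylsilyloxy)-5-(trimethylsilyl)pent-4-yn-1-yl]-1,3-dithiane
Product: 19 2-[(R)-2-methyl-2-(triethylsilyloxy)pent-4-en-1-yl]-2-[(S)-2-(tert-butyldimethylsilyloxy)pent-4-yn-1-yl]-1,3-dithiane
Conditions: K2CO3 (cat.), MeOH/THF, rt
Reagents that add atoms: none
Why: Base-catalysed methanolysis of the alkynyl C–Si bond (protodesilylation); the hindered secondary and tertiary silyl ethers are stable to these conditions.

Step 9
Reactants: 19 2-[(R)-2-methyl-2-(triethylsilyloxy)pent-4-en-1-yl]-2-[(S)-2-(tert-butyldimethylsilyloxy)pent-4-yn-1-yl]-1,3-dithiane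
Product: 21 2-[(R)-2-methyl-2-(triethylsilyloxy)pent-4-en-1-yl]-2-[(R)-2-(tert-butyldimethylsilyloxy)-4-iodopent-4-en-1-yl]-1,3-dithiane, via iodoalkenyl borane 20 (not isolated)
Conditions: B-I-9-BBN, CH2Cl2/hexane, −20 → 0 °C; AcOH, 0 °C; aq NaHCO3
Reagents that add atoms: B-iodo-9-borabicyclo[3.3.1]nonane, IB1C2CCCC1CCC2
Why: Haloboration–protonolysis: syn addition of B–I to the terminal alkyne places iodine on the internal carbon C10, and acetic acid cleaves the alkenyl C–B bond with retention; alkenes do not undergo haloboration, and the low temperature limits attack of the boron Lewis acid on the silyl ethers and the thioketal. The C8 descriptor changes to R only because iodine raises the priority of C9.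

Step 10
Reactants: 21 2-[(R)-2-methyl-2-(triethylsilyloxy)pent-4-en-1-yl]-2-[(R)-2-(tert-butyldimethylsilyloxy)-4-iodopent-4-en-1-yl]-1,3-dithiane
Product: 23 (R)-5-{2-[(R)-2-(tert-butyldimethylsilyloxy)-4-iodopent-4-en-1-yl]-1,3-dithian-2-yl}-4-methyl-4-(triethylsilyloxy)pentan-1-ol, via B-alkyl borane 22 (not isolated)
Conditions: 9-BBN, THF, 0 °C → rt; NaBO3·4H2O, H2O, rt
Reagents that add atoms: sodium perborate (NaBO3, used as the tetrahydrate), [Na+].[O-]OB=O
Why: Anti-Markovnikov hydroboration of the monosubstituted alkene, the iodoalkene being deactivated by the halogen (the selectivity exploited in B-alkyl cross-coupling precursors); perborate oxidises the C–B bond without oxidising sulfur.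

Step 11
Reactants: 23 (R)-5-{2-[(R)-2-(tert-butyldimethylsilyloxy)-4-iodopent-4-en-1-yl]-1,3-dithian-2-yl}-4-methyl-4-(triethylsilyloxy)pentan-1-ol
Product: 24 (R)-5-{2-[(R)-2-(tert-butyldimethylsilyloxy)-4-iodopent-4-en-1-yl]-1,3-dithian-2-yl}-4-methyl-4-(triethylsilyloxy)pentanal
Conditions: SO3·pyridine, DMSO, i-Pr2NEt, CH2Cl2, 0 °C
Reagents that add atoms: none
Why: Parikh–Doering oxidation; activated DMSO oxidises the primary alcohol to the aldehyde and leaves the thioketal and the vinyl iodide untouched.

Step 12
Reactants: 24 (R)-5-{2-[(R)-2-(tert-butyldimethylsilyloxy)-4-iodopent-4-en-1-yl]-1,3-dithian-2-yl}-4-methyl-4-(triethylsilyloxy)pentanal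
Product: 25 (4R,8S)-8-(tert-butyldimethylsilyloxy)-4-methyl-10-methylidene-6,6-(propane-1,3-diyldisulfanediyl)-4-(triethylsilyloxy)cyclodecan-1-ol (C1 epimers)
Conditions: CrCl2 (10 equiv), NiCl2 (0.1 equiv), DMSO/THF, rt, 0.003 M, slow addition
Reagents that add atoms: none
Why: Nozaki–Hiyama–Kishi reaction: zerovalent nickel inserts into the C–I bond, the alkenyl group is passed to trivalent chromium, and the alkenylchromium adds to the aldehyde only, closing C1–C10; high dilution and the fully substituted C4 and C6 favour cyclisation, and the new C1 carbinol needs no control because it is oxidised next.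

Step 13
Reactants: 25 (4R,8S)-8-(tert-butyldimethylsilyloxy)-4-methyl-10-methylidene-6,6-(propane-1,3-diyldisulfanediyl)-4-(triethylsilyloxy)cyclodecan-1-ol
Product: 26 (4R,8S)-8-(tert-butyldimethylsilyloxy)-4-methyl-10-methylidene-6,6-(propane-1,3-diyldisulfanediyl)-4-(triethylsilyloxy)cyclodecan-1-one
Conditions: SO3·pyridine, DMSO, i-Pr2NEt, CH2Cl2, 0 °C → rt
Reagents that add atoms: none
Why: Parikh–Doering oxidation of both carbinol epimers to one α-methylene ketone; hypervalent iodine oxidants are avoided because they can cleave dithianes, and 26 is used at once because of its Michael reactivity.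

Step 14
Reactants: 26 (4R,8S)-8-(tert-butyldimethylsilyloxy)-4-methyl-10-methylidene-6,6-(propane-1,3-diyldisulfanediyl)-4-(triethylsilyloxy)cyclodecan-1-one
Product: 27 (4R,8S,10R)-8-(tert-butyldimethylsilyloxy)-4,10-dimethyl-6,6-(propane-1,3-diyldisulfanediyl)-4-(triethylsilyloxy)cyclodecan-1-one
Conditions: [(Ph3P)CuH]6, H2O (5 equiv), benzene/THF, rt; then DBU, toluene, rt if equilibration at C10 is required
Reagents that add atoms: none
Why: Conjugate reduction by copper hydride delivers hydride to the unhindered exo-methylene carbon, and the copper enolate is protonated at C10 by water; C10 stays α to a ketone, so the epimers can be equilibrated with base toward the assumed more stable 10R isomer, with separation and recycling of the other.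

Step 15
Reactants: 27 (4R,8S,10R)-8-(tert-butyldimethylsilyloxy)-4,10-dimethyl-6,6-(propane-1,3-diyldisulfanediyl)-4-(triethylsilyloxy)cyclodecan-1-one
Product: 29 (1S,4R,8S,10R)-8-(tert-butyldimethylsilyloxy)-1,4-epoxy-1-methoxy-4,10-dimethyl-6,6-(propane-1,3-diyldisulfanediyl)cyclodecane, via bridged hemiketal 28 (not isolated)
Conditions: CSA (0.1 equiv), MeOH/CH2Cl2, 0 °C → rt
Reagents that add atoms: methanol, CO
Why: Acid-catalysed methanolysis removes the triethylsilyl ether (far more acid-labile than the hindered secondary TBS ether); the freed O4–H adds across the ring to the C1 ketone, and exchange through the oxocarbenium ion gives the bridged methyl ketal. C1 is fixed as S by C4 because the oxygen bridge can only span cis positions.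

Step 16
Reactants: 29 (1S,4R,8S,10R)-8-(tert-butyldimethylsilyloxy)-1,4-epoxy-1-methoxy-4,10-dimethyl-6,6-(propane-1,3-diyldisulfanediyl)cyclodecane
Product: 30 (1S,4R,8S,10R)-8-(tert-butyldimethylsilyloxy)-1,4-epoxy-1-methoxy-4,10-dimethylcyclodecan-6-one
Conditions: Hg(ClO4)2·3H2O, CaCO3, THF/H2O, 0 °C
Reagents that add atoms: water, O
Why: Thiophilic divalent mercury activates the thioketal for hydrolysis within minutes; the CaCO3 buffer keeps the medium near neutral so that the methyl ketal and the silyl ether survive.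

Step 17
Reactants: 31 methyl 2-(hydroxymethyl)acrylate
Product: 32 methyl 2-[(tert-butyldimethylsilyloxy)methyl]acrylate
Conditions: TBSCl, imidazole, CH2Cl2, 0 °C → rt
Reagents that add atoms: tert-butyldimethylsilyl chloride, CC(C)(C)[Si](C)(C)Cl
Why: Standard imidazole-mediated silylation of a primary alcohol.

Step 18
Reactants: 32 methyl 2-[(tert-butyldimethylsilyloxy)methyl]acrylate
Product: 33 methyl 3-(tert-butyldimethylsilyloxy)-2-oxopropanoate
Conditions: O3, CH2Cl2, −78 °C; Me2S, −78 °C → rt
Reagents that add atoms: ozone, [O-][O+]=O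
Why: Ozonolysis of the 1,1-disubstituted alkene with reductive work-up gives the α-keto ester and formaldehyde; the product is dried azeotropically and used fresh because α-keto esters hydrate readily.

Step 19
Reactants: 30 (1S,4R,8S,10R)-8-(tert-butyldimethylsilyloxy)-1,4-epoxy-1-methoxy-4,10-dimethylcyclodecan-6-one; 33 methyl 3-(tert-butyldimethylsilyloxy)-2-oxopropanoate
Product: 36 methyl 3-(tert-butyldimethylsilyloxy)-2-hydroxy-2-[(1S,4R,8S,10R)-8-(tert-butyldimethylsilyloxy)-1,4-epoxy-1-methoxy-4,10-dimethyl-6-oxocyclodecan-7-yl]propanoate (epimers at C7 and C11), via lithium enolate 34 (not isolated), via chlorozinc enolate 35 (not isolated)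
Conditions: LDA, THF, −78 °C; ZnCl2, −78 °C; 33, −78 °C; AcOH quench at −78 °C
Reagents that add atoms: none
Why: Kinetic deprotonation by the bulky amide is expected at C7, a methylene next to a secondary carbon, and not at C5, a neopentyl-type methylene next to the quaternary bridgehead C4; the zinc enolate, less basic than the lithium enolate, adds to the very electrophilic ketone carbonyl of 33 (aldol addition) without enolising it. Low temperature suppresses β-elimination of the C8 silyloxy group, and the uncontrolled centres C7 and C11 disappear in the next steps.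

Step 20
Reactants: 36 methyl 3-(tert-butyldimethylsilyloxy)-2-hydroxy-2-[(1S,4R,8S,10R)-8-(tert-butyldimethylsilyloxy)-1,4-epoxy-1-methoxy-4,10-dimethyl-6-oxocyclodecan-7-yl]propanoate
Product: 37 methyl 3-(tert-butyldimethylsilyloxy)-2-[(1S,4R,8S,10R)-8-(tert-butyldimethylsilyloxy)-1,4-epoxy-1-methoxy-4,10-dimethyl-6-oxocyclodecan-7-ylidene]propanoate (both alkene isomers)
Conditions: Ph2S[OC(CF3)2Ph]2 (Martin sulfurane), CH2Cl2, 0 °C → rt
Reagents that add atoms: none
Why: Dehydration of the tertiary alcohol through its alkoxysulfonium ion; the C7 hydrogen, α to the ketone, is the acidic β-hydrogen, so the alkene forms at C7=C11. The neutral conditions spare the ketal and silyl ethers and make the aldol step irreversible; both geometric isomers are expected.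

Step 21
Reactants: 37 methyl 3-(tert-butyldimethylsilyloxy)-2-[(1S,4R,8S,10R)-8-(tert-butyldimethylsilyloxy)-1,4-epoxy-1-methoxy-4,10-dimethyl-6-oxocyclodecan-7-ylidene]propanoate
Product: 38 (1S,4R,8S,10R)-8,13-bis(tert-butyldimethylsilyloxy)-1,4-epoxy-6-hydroxy-1-methoxygermacr-7(11)-en-12,6-olide (C6 epimers)
Conditions: Me3SnOH, ClCH2CH2Cl, 70 °C; cold 0.05 M HCl wash; hν (365 nm), CH2Cl2, rt for material that has not cyclised
Reagents that add atoms: trimethyltin hydroxide, C[Sn](C)(C)O
Why: Me3SnOH cleaves the methyl ester under nearly neutral conditions; the acid with its carboxyl cis to the C6 ketone closes to the cyclic pseudo-acid (ring–chain tautomerism of cis-4-oxo-2-enoic acids). The trans acid is converted by photochemical E/Z isomerisation, with cyclisation removing the cis isomer from the photoequilibrium.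

Step 22
Reactants: 38 (1S,4R,8S,10R)-8,13-bis(tert-butyldimethylsilyloxy)-1,4-epoxy-6-hydroxy-1-methoxygermacr-7(11)-en-12,6-olide
Product: 39 (1S,4R,5E,8S,10R)-8,13-bis(tert-butyldimethylsilyloxy)-1,4-epoxy-1-methoxygermacra-5,7(11)-dien-12,6-olide
Conditions: (CF3CO)2O, Et3N, CH2Cl2, −20 → 0 °C
Reagents that add atoms: none
Why: Acylation of the lactol hydroxyl and loss of trifluoroacetate with removal of a C5 proton, the usual dehydration of a γ-hydroxybutenolide to a γ-ylidenebutenolide; only C5 carries hydrogen, and the oxygen-bridged nine-membered ring holds C4 and C7 cis on the new double bond, which is the 5E geometry.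

Step 23
Reactants: 39 (1S,4R,5E,8S,10R)-8,13-bis(tert-butyldimethylsilyloxy)-1,4-epoxy-1-methoxygermacra-5,7(11)-dien-12,6-olide
Product: 40 (1S,4R,5E,8S,10R)-1,4-epoxy-8,13-dihydroxy-1-methoxygermacra-5,7(11)-dien-12,6-olide
Conditions: Et3N·3HF, MeCN/THF, rt → 40 °C
Reagents that add atoms: none
Why: Fluoride-mediated cleavage of both silyl ethers under buffered, weakly acidic conditions that spare the ketal and the enol lactone; the lactone cannot migrate to O8 because C12 is trans to C8 across C7=C11.

Step 24
Reactants: 40 (1S,4R,5E,8S,10R)-1,4-epoxy-8,13-dihydroxy-1-methoxygermacra-5,7(11)-dien-12,6-olide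
Product: 41 (1S,4R,5E,8S,10R)-13-acetoxy-1,4-epoxy-8-hydroxy-1-methoxygermacra-5,7(11)-dien-12,6-olide
Conditions: Ac2O (1.2 equiv), 2,4,6-collidine, CH2Cl2, −20 → 0 °C
Reagents that add atoms: acetic anhydride, CC(=O)OC(C)=O
Why: Selective acetylation of the primary allylic hydroxyl over the hindered secondary C8 hydroxyl, using limiting anhydride and a weak, non-nucleophilic base at low temperature.

Step 25
Reactants: 42 (R)-3-bromo-2-hydroxy-2-methylpropanoic acid
Product: 43 (S)-2-methyloxirane-2-carboxylic acid
Conditions: KOH (2.1 equiv), H2O/MeOH, 0 °C → rt; cold aq H2SO4 to pH 3, EtOAc extraction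
Reagents that add atoms: none
Why: Intramolecular Williamson closure of the tertiary alkoxide onto the primary bromide; the stereocentre is not a reaction centre, and the descriptor changes from R to S only through the priority change.

Step 26
Reactants: 41 (1S,4R,5E,8S,10R)-13-acetoxy-1,4-epoxy-8-hydroxy-1-methoxygermacra-5,7(11)-dien-12,6-olide; 43 (S)-2-methyloxirane-2-carboxylic acid
Product: 44 (1S,4R,5E,8S,10R)-13-acetoxy-1,4-epoxy-1-methoxy-8-[(S)-2-methyloxirane-2-carbonyloxy]germacra-5,7(11)-dien-12,6-olide
Conditions: 2-methyl-6-nitrobenzoic anhydride, Et3N, DMAP, CH2Cl2, rt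
Reagents that add atoms: none
Why: Shiina esterification: the mixed anhydride of 43 transfers its acyl group to the hindered C8 alcohol under DMAP catalysis; the conditions are chloride-free, so the epoxide is kept, and the C1 methyl ketal prevents interference by a free hemiketal.

Step 27
Reactants: 44 (1S,4R,5E,8S,10R)-13-acetoxy-1,4-epoxy-1-methoxy-8-[(S)-2-methyloxirane-2-carbonyloxy]germacra-5,7(11)-dien-12,6-olide
Product: 46 (1S,4R,5E,8S,10R)-13-acetoxy-8-[(R)-3-chloro-2-hydroxy-2-methylpropanoyloxy]-1,4-epoxy-1-hydroxygermacra-5,7(11)-dien-12,6-olide (CNP0414417.3), via chlorohydrin methyl ketal 45 (not isolated)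
Conditions: HCl (4 M in dioxane), CH2Cl2, 0 °C; then THF/H2O, rt
Reagents that add atoms: hydrogen chloride, Cl; water, O
Why: Chloride opens the protonated glycidic ester at its unsubstituted CH2 (SN2; the quaternary α-carbon is shielded and deactivated by the ester), so C2′ is untouched and becomes R by the priority change; aqueous acid then hydrolyses the bridged methyl ketal through its oxocarbenium ion to the hemiketal, whose configuration is again dictated by the bridge.

## Compound list

1 | 1,3-dithiane | C1CSCSC1 | starting material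
2 | 2-lithio-1,3-dithiane | [Li]C1SCCCS1 | intermediate
3 | 2-(tert-butyldimethylsilyl)-1,3-dithiane | CC(C)(C)[Si](C)(C)C1SCCCS1 | intermediate
4 | trimethylsilylacetylene | C#C[Si](C)(C)C | starting material
5 | (S)-epichlorohydrin | ClC[C@@H]1CO1 | starting material
6 | lithium (trimethylsilyl)acetylide | [Li]C#C[Si](C)(C)C | intermediate
7 | (S)-1-chloro-5-(trimethylsilyl)pent-4-yn-2-ol | ClC[C@@H](O)CC#C[Si](C)(C)C | intermediate
8 | (S)-trimethyl[3-(oxiran-2-yl)prop-1-yn-1-yl]silane | C[Si](C)(C)C#CC[C@H]1CO1 | intermediate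
9 | (S)-2-methylglycidol | OC[C@@]1(C)CO1 | starting material
10 | vinylmagnesium bromide | C=C[Mg]Br | starting material
11 | (R)-2-methylpent-4-ene-1,2-diol | C=CC[C@@](C)(O)CO | intermediate
12 | (R)-2-hydroxy-2-methylpent-4-en-1-yl 4-methylbenzenesulfonate | C=CC[C@@](C)(O)COS(=O)(=O)c1ccc(C)cc1 | intermediate
13 | (R)-2-allyl-2-methyloxirane | C=CC[C@]1(C)CO1 | intermediate
14 | 2-lithio-2-(tert-butyldimethylsilyl)-1,3-dithiane | CC(C)(C)[Si](C)(C)C1([Li])SCCCS1 | intermediate
15 | lithium (S)-1-[2-(tert-butyldimethylsilyl)-1,3-dithian-2-yl]-5-(trimethylsilyl)pent-4-yn-2-olate | CC(C)(C)[Si](C)(C)C1(SCCCS1)C[C@@H](O[Li])CC#C[Si](C)(C)C | intermediate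
16 | 2-lithio-2-[(S)-2-(tert-butyldimethylsilyloxy)-5-(trimethylsilyl)pent-4-yn-1-yl]-1,3-dithiane | [Li]C1(SCCCS1)C[C@@H](O[Si](C)(C)C(C)(C)C)CC#C[Si](C)(C)C | intermediate
17 | (R)-1-{2-[(S)-2-(tert-butyldimethylsilyloxy)-5-(trimethylsilyl)pent-4-yn-1-yl]-1,3-dithian-2-yl}-2-methylpent-4-en-2-ol | C=CC[C@@](C)(O)CC1(SCCCS1)C[C@@H](O[Si](C)(C)C(C)(C)C)CC#C[Si](C)(C)C | intermediate
18 | 2-[(R)-2-methyl-2-(triethylsilyloxy)pent-4-en-1-yl]-2-[(S)-2-(tert-butyldimethylsilyloxy)-5-(trimethylsilyl)pent-4-yn-1-yl]-1,3-dithiane | C=CC[C@@](C)(O[Si](CC)(CC)CC)CC1(SCCCS1)C[C@@H](O[Si](C)(C)C(C)(C)C)CC#C[Si](C)(C)C | intermediate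
19 | 2-[(R)-2-methyl-2-(triethylsilyloxy)pent-4-en-1-yl]-2-[(S)-2-(tert-butyldimethylsilyloxy)pent-4-yn-1-yl]-1,3-dithiane | C=CC[C@@](C)(O[Si](CC)(CC)CC)CC1(SCCCS1)C[C@@H](O[Si](C)(C)C(C)(C)C)CC#C | intermediate
20 | (Z)-2-iodoalk-1-enyl-9-BBN adduct of 19 (boron on C14, iodine on C10) | C=CC[C@@](C)(O[Si](CC)(CC)CC)CC1(SCCCS1)C[C@@H](O[Si](C)(C)C(C)(C)C)C/C(I)=C/B1C2CCCC1CCC2 | intermediate
21 | 2-[(R)-2-methyl-2-(triethylsilyloxy)pent-4-en-1-yl]-2-[(R)-2-(tert-butyldimethylsilyloxy)-4-iodopent-4-en-1-yl]-1,3-dithiane | C=CC[C@@](C)(O[Si](CC)(CC)CC)CC1(SCCCS1)C[C@@H](O[Si](C)(C)C(C)(C)C)CC(I)=C | intermediate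
22 | B-alkyl-9-BBN adduct of 21 (boron on C1) | C(CC[C@@](C)(O[Si](CC)(CC)CC)CC1(SCCCS1)C[C@@H](O[Si](C)(C)C(C)(C)C)CC(I)=C)B1C2CCCC1CCC2 | intermediate
23 | (R)-5-{2-[(R)-2-(tert-butyldimethylsilyloxy)-4-iodopent-4-en-1-yl]-1,3-dithian-2-yl}-4-methyl-4-(triethylsilyloxy)pentan-1-ol | OCCC[C@@](C)(O[Si](CC)(CC)CC)CC1(SCCCS1)C[C@@H](O[Si](C)(C)C(C)(C)C)CC(I)=C | intermediate
24 | (R)-5-{2-[(R)-2-(tert-butyldimethylsilyloxy)-4-iodopent-4-en-1-yl]-1,3-dithian-2-yl}-4-methyl-4-(triethylsilyloxy)pentanal | O=CCC[C@@](C)(O[Si](CC)(CC)CC)CC1(SCCCS1)C[C@@H](O[Si](C)(C)C(C)(C)C)CC(I)=C | intermediate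
25 | (4R,8S)-8-(tert-butyldimethylsilyloxy)-4-methyl-10-methylidene-6,6-(propane-1,3-diyldisulfanediyl)-4-(triethylsilyloxy)cyclodecan-1-ol, C1 epimers | OC1CC[C@@](C)(O[Si](CC)(CC)CC)CC2(SCCCS2)C[C@@H](O[Si](C)(C)C(C)(C)C)CC1=C | intermediate
26 | (4R,8S)-8-(tert-butyldimethylsilyloxy)-4-methyl-10-methylidene-6,6-(propane-1,3-diyldisulfanediyl)-4-(triethylsilyloxy)cyclodecan-1-one | O=C1CC[C@@](C)(O[Si](CC)(CC)CC)CC2(SCCCS2)C[C@@H](O[Si](C)(C)C(C)(C)C)CC1=C | intermediate
27 | (4R,8S,10R)-8-(tert-butyldimethylsilyloxy)-4,10-dimethyl-6,6-(propane-1,3-diyldisulfanediyl)-4-(triethylsilyloxy)cyclodecan-1-one | O=C1CC[C@@](C)(O[Si](CC)(CC)CC)CC2(SCCCS2)C[C@@H](O[Si](C)(C)C(C)(C)C)C[C@H]1C | intermediate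
28 | (1S,4R,8S,10R)-8-(tert-butyldimethylsilyloxy)-1,4-epoxy-4,10-dimethyl-6,6-(propane-1,3-diyldisulfanediyl)cyclodecan-1-ol | O[C@@]12CC[C@@](C)(O1)CC3(SCCCS3)C[C@@H](O[Si](C)(C)C(C)(C)C)C[C@H]2C | intermediate
29 | (1S,4R,8S,10R)-8-(tert-butyldimethylsilyloxy)-1,4-epoxy-1-methoxy-4,10-dimethyl-6,6-(propane-1,3-diyldisulfanediyl)cyclodecane | CO[C@@]12CC[C@@](C)(O1)CC3(SCCCS3)C[C@@H](O[Si](C)(C)C(C)(C)C)C[C@H]2C | intermediate
30 | (1S,4R,8S,10R)-8-(tert-butyldimethylsilyloxy)-1,4-epoxy-1-methoxy-4,10-dimethylcyclodecan-6-one | CO[C@@]12CC[C@@](C)(O1)CC(=O)C[C@@H](O[Si](C)(C)C(C)(C)C)C[C@H]2C | intermediate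
31 | methyl 2-(hydroxymethyl)acrylate | COC(=O)C(=C)CO | starting material
32 | methyl 2-[(tert-butyldimethylsilyloxy)methyl]acrylate | COC(=O)C(=C)CO[Si](C)(C)C(C)(C)C | intermediate
33 | methyl 3-(tert-butyldimethylsilyloxy)-2-oxopropanoate | COC(=O)C(=O)CO[Si](C)(C)C(C)(C)C | intermediate
34 | lithium C6–C7 enolate of 30 | CO[C@@]12CC[C@@](C)(O1)CC(O[Li])=C[C@@H](O[Si](C)(C)C(C)(C)C)C[C@H]2C | intermediate
35 | chlorozinc C6–C7 enolate of 30 | CO[C@@]12CC[C@@](C)(O1)CC(O[Zn]Cl)=C[C@@H](O[Si](C)(C)C(C)(C)C)C[C@H]2C | intermediate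
36 | methyl 3-(tert-butyldimethylsilyloxy)-2-hydroxy-2-[(1S,4R,8S,10R)-8-(tert-butyldimethylsilyloxy)-1,4-epoxy-1-methoxy-4,10-dimethyl-6-oxocyclodecan-7-yl]propanoate, epimers at C7 and C11 | CO[C@@]12CC[C@@](C)(O1)CC(=O)C(C(O)(CO[Si](C)(C)C(C)(C)C)C(=O)OC)[C@@H](O[Si](C)(C)C(C)(C)C)C[C@H]2C | intermediate
37 | methyl 3-(tert-butyldimethylsilyloxy)-2-[(1S,4R,8S,10R)-8-(tert-butyldimethylsilyloxy)-1,4-epoxy-1-methoxy-4,10-dimethyl-6-oxocyclodecan-7-ylidene]propanoate, both C7=C11 isomers | CO[C@@]12CC[C@@](C)(O1)CC(=O)C(=C(CO[Si](C)(C)C(C)(C)C)C(=O)OC)[C@@H](O[Si](C)(C)C(C)(C)C)C[C@H]2C | intermediate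
38 | (1S,4R,8S,10R)-8,13-bis(tert-butyldimethylsilyloxy)-1,4-epoxy-6-hydroxy-1-methoxygermacr-7(11)-en-12,6-olide, C6 epimers | CC(C)(C)[Si](C)(C)OCC1=C2C(O)(C[C@@]3(C)CC[C@](OC)(O3)[C@H](C)C[C@@H]2O[Si](C)(C)C(C)(C)C)OC1=O | intermediate
39 | (1S,4R,5E,8S,10R)-8,13-bis(tert-butyldimethylsilyloxy)-1,4-epoxy-1-methoxygermacra-5,7(11)-dien-12,6-olide | CC(C)(C)[Si](C)(C)OCC1=C2/C(=C\[C@@]3(C)CC[C@](OC)(O3)[C@H](C)C[C@@H]2O[Si](C)(C)C(C)(C)C)OC1=O | intermediate
40 | (1S,4R,5E,8S,10R)-1,4-epoxy-8,13-dihydroxy-1-methoxygermacra-5,7(11)-dien-12,6-olide | OCC1=C2/C(=C\[C@@]3(C)CC[C@](OC)(O3)[C@H](C)C[C@@H]2O)OC1=O | intermediate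
41 | (1S,4R,5E,8S,10R)-13-acetoxy-1,4-epoxy-8-hydroxy-1-methoxygermacra-5,7(11)-dien-12,6-olide | CC(=O)OCC1=C2/C(=C\[C@@]3(C)CC[C@](OC)(O3)[C@H](C)C[C@@H]2O)OC1=O | intermediate
42 | (R)-3-bromo-2-hydroxy-2-methylpropanoic acid | OC(=O)[C@@](C)(O)CBr | starting material
43 | (S)-2-methyloxirane-2-carboxylic acid | OC(=O)[C@]1(C)CO1 | intermediate
44 | (1S,4R,5E,8S,10R)-13-acetoxy-1,4-epoxy-1-methoxy-8-[(S)-2-methyloxirane-2-carbonyloxy]germacra-5,7(11)-dien-12,6-olide | CC(=O)OCC1=C2/C(=C\[C@@]3(C)CC[C@](OC)(O3)[C@H](C)C[C@@H]2OC(=O)[C@]4(C)CO4)OC1=O | intermediate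
45 | (1S,4R,5E,8S,10R)-13-acetoxy-8-[(R)-3-chloro-2-hydroxy-2-methylpropanoyloxy]-1,4-epoxy-1-methoxygermacra-5,7(11)-dien-12,6-olide | CC(=O)OCC1=C2/C(=C\[C@@]3(C)CC[C@](OC)(O3)[C@H](C)C[C@@H]2OC(=O)[C@@](C)(O)CCl)OC1=O | intermediate
46 | (1S,4R,5E,8S,10R)-13-acetoxy-8-[(R)-3-chloro-2-hydroxy-2-methylpropanoyloxy]-1,4-epoxy-1-hydroxygermacra-5,7(11)-dien-12,6-olide (CNP0414417.3) | CC(=O)OCC1=C2/C(=C\[C@@]3(C)CC[C@](O)(O3)[C@H](C)C[C@@H]2OC(=O)[C@@](C)(O)CCl)OC1=O | target

## Step count and least certain steps

Total step count: 27. Longest linear sequence: 21 steps (steps 4–16, 19–24, 26 and 27, counted from 9).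

**Step 6 (key step).** Three processes could spoil it. Silicon may migrate before epoxide 8 is consumed, which leads to double addition of 8. The regenerated carbanion may take a propargylic proton from C9, and the resulting anion would expel the C8 silanolate. The hindered 2,2-disubstituted epoxide 13 may open too slowly, so the carbanion is quenched. The fallback is a stepwise bis-alkylation in the opposite order, so that no carbanion is ever generated next to propargylic hydrogens. It sets out from 1 and returns at 18. Lithiated 2 (n-BuLi) opens 13 to give (R)-1-(1,3-dithian-2-yl)-2-methylpent-4-en-2-ol F1. TESOTf with 2,6-lutidine gives 2-[(R)-2-methyl-2-(triethylsilyloxy)pent-4-en-1-yl]-1,3-dithiane F2. Metalation with t-BuLi in THF/HMPA at −78 °C and addition of 8 give (S)-1-{2-[(R)-2-methyl-2-(triethylsilyloxy)pent-4-en-1-yl]-1,3-dithian-2-yl}-5-(trimethylsilyl)pent-4-yn-2-ol F3. Silylation with TBSOTf and 2,6-lutidine gives 18.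

**Step 19.** Deprotonation may occur on the C5 side; that enolate would expel the C4 ketal oxygen, or the aldol would be attached to the wrong carbon. Proton transfer from 33 to the enolate is a second failure mode. The fallback separates the regiochemical decision from the C–C bond formation. It sets out from 30 and returns at 36. Silylation of 30 (LDA then TESCl, or TESOTf with Et3N) gives the enol ethers, from which (1S,4R,8S,10R)-8-(tert-butyldimethylsilyloxy)-1,4-epoxy-1-methoxy-4,10-dimethyl-6-(triethylsilyloxy)cyclodec-6-ene F12 is isolated. The C5 regioisomer is hydrolysed back to 30 and recycled. A Mukaiyama aldol addition of F12 to 33, catalysed by Cu(OTf)2 in CH2Cl2 at −78 °C and followed by mild acidic removal of the silyl group from the aldol oxygen, gives 36.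

**Step 12.** Intermolecular coupling to oligomers, or simple reduction of the C–I bond, may outrun closure of the strained ten-membered ring. The fallback closes the same bond by a nickel-catalysed reductive cyclisation of an alkynyl aldehyde and needs no vinyl iodide. It sets out from 18 and returns at 25. Hydroboration–oxidation of 18 (9-BBN, then NaBO3) gives (R)-5-{2-[(S)-2-(tert-butyldimethylsilyloxy)-5-(trimethylsilyl)pent-4-yn-1-yl]-1,3-dithian-2-yl}-4-methyl-4-(triethylsilyloxy)pentan-1-ol F5. K2CO3 in MeOH gives the terminal alkyne (R)-5-{2-[(S)-2-(tert-butyldimethylsilyloxy)pent-4-yn-1-yl]-1,3-dithian-2-yl}-4-methyl-4-(triethylsilyloxy)pentan-1-ol F6. Parikh–Doering oxidation gives the corresponding pentanal F7. Ni(cod)2 with a bulky N-heterocyclic carbene ligand and Et3SiH at high dilution joins the internal alkyne carbon to the aldehyde and gives (4R,8S)-8-(tert-butyldimethylsilyloxy)-4-methyl-10-methylidene-6,6-(propane-1,3-diyldisulfanediyl)-1,4-bis(triethylsilyloxy)cyclodecane F8. Selective methanolysis of its secondary allylic silyl ether (PPTS, MeOH, 0 °C) gives 25.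

**Step 14.** Protonation of the enolate at C10 may show poor facial selectivity, and the base equilibrium may not favour 10R. The fallback sets C10 by a hydroxyl-directed hydrogenation, which needs the sulfur removed first. It sets out from 25 and returns at 30. The C1 epimers of 25 are separated, and the epimer that directs hydrogen to the required face is used (the other is inverted by a Mitsunobu reaction). MeI and CaCO3 in aqueous MeCN remove the dithiane and give (4R,8S)-8-(tert-butyldimethylsilyloxy)-1-hydroxy-4-methyl-10-methylidene-4-(triethylsilyloxy)cyclodecan-6-one F9. Hydrogenation with [Ir(cod)(PCy3)(py)]PF6 under H2 gives (4R,8S,10R)-8-(tert-butyldimethylsilyloxy)-1-hydroxy-4,10-dimethyl-4-(triethylsilyloxy)cyclodecan-6-one F10. Parikh–Doering oxidation gives (4R,8S,10R)-8-(tert-butyldimethylsilyloxy)-4,10-dimethyl-4-(triethylsilyloxy)cyclodecane-1,6-dione F11. CSA in MeOH then removes the triethylsilyl group and closes the C1 ketal selectively, because only C1 can form the five-membered bridge, giving 30.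

**Step 9.** The boron iodide is a Lewis acid and may attack the thioketal sulfur or cleave the tertiary silyl ether before haloboration is complete. The fallback installs the C10 substituent by stannylcupration. It sets out from 19 and returns at 21. Me3SnCu·SMe2 with MeOH in THF at low temperature adds tin to the internal alkyne carbon and gives 2-[(R)-2-methyl-2-(triethylsilyloxy)pent-4-en-1-yl]-2-[(R)-2-(tert-butyldimethylsilyloxy)-4-(trimethylstannyl)pent-4-en-1-yl]-1,3-dithiane F4. Iodine in anhydrous CH2Cl2 at −78 °C exchanges tin for iodine much faster than it attacks the thioketal, and gives 21.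

## Further compounds

F1 | step 6 | (R)-1-(1,3-dithian-2-yl)-2-methylpent-4-en-2-ol | C=CC[C@@](C)(O)CC1SCCCS1
F2 | step 6 | 2-[(R)-2-methyl-2-(triethylsilyloxy)pent-4-en-1-yl]-1,3-dithiane | C=CC[C@@](C)(O[Si](CC)(CC)CC)CC1SCCCS1
F3 | step 6 | (S)-1-{2-[(R)-2-methyl-2-(triethylsilyloxy)pent-4-en-1-yl]-1,3-dithian-2-yl}-5-(trimethylsilyl)pent-4-yn-2-ol | C=CC[C@@](C)(O[Si](CC)(CC)CC)CC1(SCCCS1)C[C@@H](O)CC#C[Si](C)(C)C
F4 | step 9 | 2-[(R)-2-methyl-2-(triethylsilyloxy)pent-4-en-1-yl]-2-[(R)-2-(tert-butyldimethylsilyloxy)-4-(trimethylstannyl)pent-4-en-1-yl]-1,3-dithiane | C=CC[C@@](C)(O[Si](CC)(CC)CC)CC1(SCCCS1)C[C@@H](O[Si](C)(C)C(C)(C)C)CC(=C)[Sn](C)(C)C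
F5 | step 12 | (R)-5-{2-[(S)-2-(tert-butyldimethylsilyloxy)-5-(trimethylsilyl)pent-4-yn-1-yl]-1,3-dithian-2-yl}-4-methyl-4-(triethylsilyloxy)pentan-1-ol | OCCC[C@@](C)(O[Si](CC)(CC)CC)CC1(SCCCS1)C[C@@H](O[Si](C)(C)C(C)(C)C)CC#C[Si](C)(C)C
F6 | step 12 | (R)-5-{2-[(S)-2-(tert-butyldimethylsilyloxy)pent-4-yn-1-yl]-1,3-dithian-2-yl}-4-methyl-4-(triethylsilyloxy)pentan-1-ol | OCCC[C@@](C)(O[Si](CC)(CC)CC)CC1(SCCCS1)C[C@@H](O[Si](C)(C)C(C)(C)C)CC#C
F7 | step 12 | (R)-5-{2-[(S)-2-(tert-butyldimethylsilyloxy)pent-4-yn-1-yl]-1,3-dithian-2-yl}-4-methyl-4-(triethylsilyloxy)pentanal | O=CCC[C@@](C)(O[Si](CC)(CC)CC)CC1(SCCCS1)C[C@@H](O[Si](C)(C)C(C)(C)C)CC#C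
F8 | step 12 | (4R,8S)-8-(tert-butyldimethylsilyloxy)-4-methyl-10-methylidene-6,6-(propane-1,3-diyldisulfanediyl)-1,4-bis(triethylsilyloxy)cyclodecane, C1 epimers | CC[Si](CC)(CC)OC1CC[C@@](C)(O[Si](CC)(CC)CC)CC2(SCCCS2)C[C@@H](O[Si](C)(C)C(C)(C)C)CC1=C
F9 | step 14 | (4R,8S)-8-(tert-butyldimethylsilyloxy)-1-hydroxy-4-methyl-10-methylidene-4-(triethylsilyloxy)cyclodecan-6-one, single C1 epimer | OC1CC[C@@](C)(O[Si](CC)(CC)CC)CC(=O)C[C@@H](O[Si](C)(C)C(C)(C)C)CC1=C
F10 | step 14 | (4R,8S,10R)-8-(tert-butyldimethylsilyloxy)-1-hydroxy-4,10-dimethyl-4-(triethylsilyloxy)cyclodecan-6-one | OC1CC[C@@](C)(O[Si](CC)(CC)CC)CC(=O)C[C@@H](O[Si](C)(C)C(C)(C)C)C[C@H]1C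
F11 | step 14 | (4R,8S,10R)-8-(tert-butyldimethylsilyloxy)-4,10-dimethyl-4-(triethylsilyloxy)cyclodecane-1,6-dione | O=C1CC[C@@](C)(O[Si](CC)(CC)CC)CC(=O)C[C@@H](O[Si](C)(C)C(C)(C)C)C[C@H]1C
F12 | step 19 | (1S,4R,8S,10R)-8-(tert-butyldimethylsilyloxy)-1,4-epoxy-1-methoxy-4,10-dimethyl-6-(triethylsilyloxy)cyclodec-6-ene | CO[C@@]12CC[C@@](C)(O1)CC(O[Si](CC)(CC)CC)=C[C@@H](O[Si](C)(C)C(C)(C)C)C[C@H]2C
A1 | alternative 1 | open-chain furan aldehyde with C9 allylic bromide, C1 methyl ketal and C12 trimethylsilyl group | C[Si](C)(C)c1oc(C[C@@]2(C)CC[C@](OC)(O2)C(=C)CBr)c(C=O)c1COC(C)=O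
A2 | alternative 1 | furan-fused ten-membered C8 carbinol with C10 exo-methylene | C[Si](C)(C)c1oc2C[C@@]3(C)CC[C@](OC)(O3)C(=C)C[C@H](O)c2c1COC(C)=O
A3 | alternative 2 | open-chain C5 methyl carbonate with C2 phenylsulfonyl ketone on the preformed butenolide | COC(=O)OC(C(C)=C)[C@@H]1OC(=O)C(CO[Si](C)(C)C(C)(C)C)=C1[C@@H](O[Si](C)(C)C(C)(C)C)C[C@@H](C)C(=O)CS(=O)(=O)c1ccccc1
A4 | alternative 2 | ten-membered 4E-en-1-one 12,6-olide with C2 phenylsulfonyl group | CC(C)(C)[Si](C)(C)OCC1=C2[C@@H](OC1=O)/C=C(C)/C[C@H](S(=O)(=O)c3ccccc3)C(=O)[C@H](C)C[C@@H]2O[Si](C)(C)C(C)(C)C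
A5 | alternative 3 | macrocyclic hemiketal Z-β-iodoenone (C6 ketone, C7=C11, iodine on C11) | CC(C)(C)[Si](C)(C)OC/C(I)=C1/C(=O)C[C@@]2(C)CC[C@](O)(O2)[C@H](C)C[C@@H]1O[Si](C)(C)C(C)(C)C
A6 | alternative 3 | 8,13-bis(tert-butyldimethylsilyl) ether of the tricyclic hemiketal butenolide core | CC(C)(C)[Si](C)(C)OCC1=C2/C(=C\[C@@]3(C)CC[C@](O)(O3)[C@H](C)C[C@@H]2O[Si](C)(C)C(C)(C)C)OC1=O
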